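Ring B, the oxane made of the ether oxygen, C12(Me), C13(HMe), C14H2, the spiro carbon C15 and C16, is not cyclised as such: its carbons C12–C15 start as a furan and C16 as the formyl group on it. An Achmatowicz-type oxidative ring expansion of flat 4,5-dimethylfurfural (step 1) turns the five-membered ring into the six-membered 3-hydroxy-2-pyrone, which already carries both methyls, the C15 oxygen and the C16 acyl carbon and is at once the diene for an asymmetric Diels–Alder cage formation. A ketenylidene-ylide Wittig then builds the tetronate on the lactone carbonyl; metathesis macrocyclisation and a reductive transannular Michael addition close the cyclopentane and eight-membered rings.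

Key step: step 1

Remark (numbering used for all compounds): C1 lactone C=O; C2=C3(OH) enol; C4(Me); C5; C6(Me); C7 ketone; C8; C9; C10; C11(OH); C12(Me, ether O); C13(Me); C14; C15 (spiro, lactone O); C16 (ether O, bonded to C2, C8, C15). The cage has three bridges between C12 and C15: O–C16, C13–C14 and C11–C10.

Remark (assumptions): the target is taken as the chelated enol tautomer of the C1/C3 beta-keto lactone, which the last step should deliver on protonation. Compounds 1, 5 and 13 are taken as purchasable. The sense of induction of the cinchona catalyst in step 8 is assumed.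

Step 1
Reactants: 1 4,5-dimethylfuran-2-carbaldehyde
Product: 4 3-hydroxy-5,6-dimethyl-2H-pyran-2-one, via keto-enal 2 (not isolated), via lactol 3 (not isolated)
Conditions: NBS, NaHCO3, THF/H2O (4:1), 0 °C; then 1 M HCl, 40 °C
Reagents that add atoms: water, O
Why: Proposed new method: NBS brominates the electron-rich furan, water adds, and the 2,5-dihydroxy-2,5-dihydrofuran opens to the Z-configured 2-oxo-enal 2, whose aldehyde hydrate closes onto the methyl ketone to give lactol 3. Acid then removes two molecules of water with enediol tautomerism to give the aromatic pyrone 4, so that the furan carbons C2 to C5 plus the formyl carbon become ring B (C15, C14, C13, C12 and C16). The closest known reactions are the Achmatowicz rearrangement of 2-furylcarbinols, here run on a furfural hydrate, and the halogen-water ring opening of furfural that is used to reach 3-hydroxy-2-pyridone. The six-membered ring closes by 6-exo-trig addition of a hydrate oxygen to the ketone carbonyl, held within reach by the Z-alkene inherited from the furan. No stereocentre is formed; the selectivity needed is oxygen cyclisation over aldol closure of the methyl ketone onto the aldehyde, which full hydration of the alpha-keto aldehyde and the acidic medium should secure.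

Step 2
Reactants: 4 3-hydroxy-5,6-dimethyl-2H-pyran-2-one; 5 ethyl (E)-3-(pinacolboryl)acrylate
Product: 6 ethyl (1R,4S,5S,6S)-4-hydroxy-1,7-dimethyl-3-oxo-6-(pinacolboryl)-2-oxabicyclo[2.2.2]oct-7-ene-5-carboxylate (C10 ester toward the lactone bridge, C11 boron toward the C13=C14 bridge)
Conditions: 9-O-(9-phenanthryl)cupreine or 9-O-(9-phenanthryl)cupreidine (10 mol %, pseudo-enantiomer chosen for the configuration of 6), EtOAc, rt
Reagents that add atoms: none
Why: Base-catalysed Diels–Alder reaction of a 3-hydroxy-2-pyrone in which the bifunctional cinchona catalyst deprotonates the 3-OH and hydrogen-bonds the acrylate, the polarised dienolate should bond C12 to the boron-bearing beta-carbon and C15 to the ester alpha-carbon, the E-geometry fixes C10 and C11 trans, an exo orientation of the ester places boron on the alkene-bridge side, and the catalyst-selected diene face sets the absolute configuration of C10, C11, C12 and C15.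

Step 3
Reactants: 6 bicyclic hydroxy lactone
Product: 8 boryl tetronate (butenolide C1(=O)–C2H=C16 spiro at C15, C16–O–C12 ether retained, C10 CO2Et, C11 Bpin, C13=C14), via ester ylide 7 (not isolated)
Conditions: Ph3P=C=C=O, PhCO2H (cat.), THF, 60 °C
Reagents that add atoms: (triphenylphosphoranylidene)ketene, O=C=C=P(c1ccccc1)(c1ccccc1)c1ccccc1
Why: Domino addition and intramolecular Wittig olefination in which the tertiary C15 hydroxyl adds to the cumulated ylide to give ester ylide 7, which olefinates the adjacent lactone carbonyl C16 through a five-membered ring, so the tetronate forms with ring B intact, no stereocentre is touched and loss of CO2 from the bridged lactone is no longer possible.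

Step 4
Reactants: 8 boryl tetronate
Product: 9 C11 alcohol (hydroxyl toward the C13=C14 bridge)
Conditions: NaBO3·4H2O, THF/H2O (1:1), rt
Reagents that add atoms: sodium perborate, O=BO[O-].[Na+]
Why: Perborate oxidation of the secondary alkylboronate proceeds by a 1,2-shift of carbon from boron to oxygen with retention, which places the C11 hydroxyl where the boron stood.

Step 5
Reactants: 9 C11 alcohol
Product: 10 13,14-dihydro compound (C13 methyl toward the O–C16 bridge)
Conditions: H2 (1 atm), [Ir(cod)(PCy3)(py)]PF6 (5 mol %), CH2Cl2, rt
Reagents that add atoms: none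
Why: Hydroxyl-directed hydrogenation in which the cationic iridium catalyst binds the C11 hydroxyl and delivers hydrogen to the alkene face that looks at the C10–C11 bridge, so the C13 methyl ends on the side of the oxygen bridge while the electron-poor tetronate alkene is left alone.

Step 6
Reactants: 10 saturated hydroxy ester
Product: 11 C9 aldehyde
Conditions: i-Bu2AlH (2.3 equiv), CH2Cl2, −78 °C; Rochelle salt work-up
Reagents that add atoms: none
Why: Partial reduction of the ethyl ester should stop at the aluminium hemiacetal, which the neighbouring C11 alkoxide chelates, and the vinylogous carbonate of the tetronate is less electrophilic than the ester.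

Step 7
Reactants: 11 C9 aldehyde
Product: 12 C10 vinyl tetronate
Conditions: Ph3PCH3Br, KN(SiMe3)2, THF, −78 to 0 °C
Reagents that add atoms: methylenetriphenylphosphorane, C=P(c1ccccc1)(c1ccccc1)c1ccccc1
Why: Wittig methylenation of the aldehyde, in which C10 already holds the arrangement trans to the C11 oxygen that should be thermodynamically preferred, so base-induced epimerisation is not expected to erode it.

Step 8
Reactants: 13 meso-2,4-dimethylglutaric anhydride
Product: 14 (2R,4S)-5-methoxy-2,4-dimethyl-5-oxopentanoic acid
Conditions: MeOH, (DHQD)2AQN (cat.), Et2O, −20 °C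
Reagents that add atoms: methanol, CO
Why: Alcoholytic desymmetrisation of a meso anhydride by a cinchona-derived general-base catalyst that differentiates the enantiotopic carbonyl groups; should the antipodal hemiester form, reducing its ester instead of its acid in step 9 would give the same lactone.

Step 9
Reactants: 14 hemiester
Product: 16 (3S,5R)-3,5-dimethyloxan-2-one, via hydroxy ester 15 (not isolated)
Conditions: BH3·SMe2, THF, 0 °C to rt; then TsOH (cat.), toluene, 80 °C
Reagents that add atoms: none
Why: Borane reduces the carboxylic acid chemoselectively beside the methyl ester, and the resulting delta-hydroxy ester 15 lactonises under acid catalysis without touching either stereocentre.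

Step 10
Reactants: 12 C10 vinyl tetronate; 16 (3S,5R)-3,5-dimethyloxan-2-one
Product: 18 C2-acylated tetronate carrying the (2S,4R)-5-hydroxy-2,4-dimethylpentanoyl chain (in equilibrium with its six-membered lactol), via dilithio tetronate 17 (not isolated)
Conditions: t-BuLi (2.2 equiv), THF, −78 °C; then 16, −78 to −40 °C; 1 M HCl quench
Reagents that add atoms: none
Why: After deprotonation of the C11 hydroxyl the tetronate alpha-position C2 is lithiated and opens the lactone by nucleophilic acyl substitution, the tetrahedral lithium lactolate resisting over-addition, so the C2–C3 bond forms and C4 and C6 come unchanged from 16.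

Step 11
Reactants: 18 hydroxy ketone
Product: 19 C7 aldehyde
Conditions: TEMPO (cat.), PhI(OAc)2, CH2Cl2, rt
Reagents that add atoms: none
Why: Oxoammonium oxidation is much faster for primary than for hindered secondary alcohols, so the C7 alcohol, drained from its lactol equilibrium, becomes the aldehyde while the C11 hydroxyl stays.

Step 12
Reactants: 19 C7 aldehyde
Product: 20 C7 allylic alcohol (both C7 epimers)
Conditions: CH2=CHMgBr, THF, −78 °C
Reagents that add atoms: vinylmagnesium bromide, C=C[Mg]Br
Why: Grignard 1,2-addition to the aldehyde, the most electrophilic carbonyl present, at low temperature, where the new C7 centre need not be controlled because it is oxidised in step 14.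

Step 13
Reactants: 20 diene
Product: 21 eleven-membered macrocyclic allylic alcohol (C8=C9)
Conditions: RuCl2(=CHPh)(H2IMes)(PCy3) (second-generation Grubbs catalyst, 10 mol %), CH2Cl2 (1 mM), 40 °C
Reagents that add atoms: none
Why: Ring-closing metathesis of the two monosubstituted alkenes should give the eleven-membered ring, with the trisubstituted tetronate alkene inert and the geometry of the new C8=C9 bond of no consequence because it is reduced in step 15.

Step 14
Reactants: 21 macrocyclic allylic alcohol
Product: 22 macrocyclic enone (C7 ketone, C8=C9)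
Conditions: MnO2, CH2Cl2, rt
Reagents that add atoms: none
Why: Manganese dioxide oxidises the allylic C7 alcohol selectively over the saturated, hindered C11 alcohol.

Step 15
Reactants: 22 macrocyclic enone
Product: 24 Abyssomicin N, via lithium enolate 23 (not isolated)
Conditions: LiBH(s-Bu)3 (2.2 equiv), THF, −78 °C to rt; then 1 M HCl
Reagents that add atoms: none
Why: Conjugate hydride addition to C9 generates the C7/C8 enolate 23, which should add transannularly (5-exo-trig Michael) to C16 of the doubly activated tetronate from the only face the macrocycle allows, setting C16 and the cis ring fusion at C8, and protonation gives the enolised beta-keto lactone.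

Compound list

1 | 4,5-dimethylfuran-2-carbaldehyde | Cc1oc(C=O)cc1C | starting material
2 | (Z)-4-methyl-2,5-dioxohex-3-enal | O=CC(=O)/C=C(/C)C(C)=O | intermediate
3 | 2,6-dihydroxy-5,6-dimethyl-2H-pyran-3(6H)-one | CC1=CC(=O)C(O)OC1(C)O | intermediate
4 | 3-hydroxy-5,6-dimethyl-2H-pyran-2-one | CC1=C(C)C=C(O)C(=O)O1 | intermediate
5 | ethyl (E)-3-(4,4,5,5-tetramethyl-1,3,2-dioxaborolan-2-yl)prop-2-enoate | CCOC(=O)/C=C/B1OC(C)(C)C(C)(C)O1 | starting material
6 | ethyl (1R,4S,5S,6S)-4-hydroxy-1,7-dimethyl-3-oxo-6-(pinacolboryl)-2-oxabicyclo[2.2.2]oct-7-ene-5-carboxylate | C[C@]12OC(=O)[C@](O)(C=C1C)[C@@H](C(=O)OCC)[C@@H]2B3OC(C)(C)C(C)(C)O3 | intermediate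
7 | C15 O-(triphenylphosphoranylidene)acetate of 6 | C[C@]12OC(=O)[C@](OC(=O)C=P(c3ccccc3)(c4ccccc4)c5ccccc5)(C=C1C)[C@@H](C(=O)OCC)[C@@H]2B6OC(C)(C)C(C)(C)O6 | intermediate
8 | boryl tetronate: spiro butenolide C1(=O)–C2H=C16 at C15 with C16–O–C12 ether, C10 CO2Et (toward O–C16 bridge), C11 Bpin (toward C13=C14 bridge) | C[C@]12OC3=CC(=O)O[C@@]3(C=C1C)[C@@H](C(=O)OCC)[C@@H]2B4OC(C)(C)C(C)(C)O4 | intermediate
9 | C11 alcohol of the tetronate cage (C13=C14 still present) | C[C@]12OC3=CC(=O)O[C@@]3(C=C1C)[C@@H](C(=O)OCC)[C@@H]2O | intermediate
10 | 13,14-dihydro tetronate cage, C13 methyl toward the O–C16 bridge, C10 CO2Et, C11 OH | C[C@]12OC3=CC(=O)O[C@@]3(C[C@@H]1C)[C@@H](C(=O)OCC)[C@@H]2O | intermediate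
11 | tetronate cage C9 aldehyde | C[C@]12OC3=CC(=O)O[C@@]3(C[C@@H]1C)[C@@H](C=O)[C@@H]2O | intermediate
12 | tetronate cage with C10 vinyl group | C[C@]12OC3=CC(=O)O[C@@]3(C[C@@H]1C)[C@@H](C=C)[C@@H]2O | intermediate
13 | meso-2,4-dimethylglutaric anhydride (cis-3,5-dimethyloxane-2,6-dione) | O=C1OC(=O)[C@H](C)C[C@@H]1C | starting material
14 | (2R,4S)-5-methoxy-2,4-dimethyl-5-oxopentanoic acid | COC(=O)[C@@H](C)C[C@@H](C)C(=O)O | intermediate
15 | methyl (2S,4R)-5-hydroxy-2,4-dimethylpentanoate | COC(=O)[C@@H](C)C[C@@H](C)CO | intermediate
16 | (3S,5R)-3,5-dimethyloxan-2-one | O=C1OC[C@H](C)C[C@@H]1C | intermediate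
17 | C2-lithio, C11-lithium alkoxide derivative of 12 | C[C@]12OC3=C([Li])C(=O)O[C@@]3(C[C@@H]1C)[C@@H](C=C)[C@@H]2O[Li] | intermediate
18 | C2-[(2S,4R)-5-hydroxy-2,4-dimethylpentanoyl] tetronate cage with C10 vinyl | C[C@]12OC3=C(C(=O)[C@@H](C)C[C@@H](C)CO)C(=O)O[C@@]3(C[C@@H]1C)[C@@H](C=C)[C@@H]2O | intermediate
19 | C7 aldehyde of 18 | C[C@]12OC3=C(C(=O)[C@@H](C)C[C@@H](C)C=O)C(=O)O[C@@]3(C[C@@H]1C)[C@@H](C=C)[C@@H]2O | intermediate
20 | C7 vinyl carbinol (C7 epimers), diene for ring closure | C[C@]12OC3=C(C(=O)[C@@H](C)C[C@@H](C)C(O)C=C)C(=O)O[C@@]3(C[C@@H]1C)[C@@H](C=C)[C@@H]2O | intermediate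
21 | eleven-membered macrocycle with C7 allylic alcohol and C8=C9 alkene | C[C@]12OC3=C4C(=O)O[C@@]3(C[C@@H]1C)[C@@H](/C=C/C(O)[C@H](C)C[C@H](C)C4=O)[C@@H]2O | intermediate
22 | macrocyclic C7 enone (C8=C9), C3 ketone on the tetronate | C[C@]12OC3=C4C(=O)O[C@@]3(C[C@@H]1C)[C@@H](/C=C/C(=O)[C@H](C)C[C@H](C)C4=O)[C@@H]2O | intermediate
23 | C7/C8 lithium enolate of the 8,9-dihydro macrocycle | C[C@]12OC3=C4C(=O)O[C@@]3(C[C@@H]1C)[C@@H](CC=C(O[Li])[C@H](C)C[C@H](C)C4=O)[C@@H]2O[Li] | intermediate
24 | Abyssomicin N (4S,6R,8R,10S,11S,12S,13S,15S,16R) | C[C@@H]1C[C@H](C)/C(O)=C2/C(=O)O[C@]34C[C@H](C)[C@]5(C)O[C@]23[C@@H](C[C@H]4[C@@H]5O)C1=O | target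

Total step count: 15. Longest linear sequence: 13 steps (steps 1–7 and 10–15).

Steps most likely to fail

Step 1 (proposed new method). The ring-opened keto-enal may close through carbon (aldol of the methyl ketone onto the aldehyde, leading to a hydroquinone), or the aldehyde may be over-oxidised before the oxygen ring closure. The fallback uses known chemistry and keeps the furan-to-pyranone ring expansion. It sets out from 1, which is reduced with NaBH4 to (4,5-dimethylfuran-2-yl)methanol F1. A classical Achmatowicz rearrangement (NBS, NaHCO3, aqueous THF) then gives 6-hydroxy-5,6-dimethyl-2H-pyran-3(6H)-one F2. Oxidation of its ring-chain tautomeric alpha-ketol with Cu(OAc)2 in aqueous acetic acid gives the keto-aldehyde, which closes and dehydrates as in step 1. The fallback comes back to the route at 4.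

Step 2. The hindered, C12-methylated dienolate may react slowly with the beta-boryl acrylate, and the ester may take the endo instead of the exo orientation, which would put boron on the wrong side of C11. The fallback sets out from 4 and uses ethyl (Z)-3-(pinacolboryl)acrylate F3 (from ethyl (Z)-3-iodoacrylate, B2pin2, PdCl2(dppf), KOAc) in the ordinary endo mode. Both substituents then face the alkene bridge, giving the all-endo adduct F4 (C10 epimer of 6). The ketenylidene-ylide olefination of step 3 converts it to the C10-epimeric boryl tetronate F5. Catalytic KOt-Bu in THF/t-BuOH then epimerises the ester alpha-carbon C10 to the trans arrangement. The fallback comes back to the route at 8.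

Step 3. The hindered tertiary alcohol may add to the cumulated ylide only slowly, and at the temperature then needed thermal loss of CO2 from the bridged lactone may compete. The fallback sets out from 6, which is O-acylated at 0 °C with bromoacetyl bromide and pyridine to the C15 bromoacetate F6. Triphenylphosphine converts F6 to the phosphonium bromide F7. Triethylamine at rt then generates ylide 7, which closes by the same intramolecular Wittig reaction. The fallback comes back to the route at 8.

Further compounds

F1 | step 1 | (4,5-dimethylfuran-2-yl)methanol | Cc1oc(CO)cc1C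
F2 | step 1 | 6-hydroxy-5,6-dimethyl-2H-pyran-3(6H)-one | CC1=CC(=O)COC1(C)O
F3 | step 2 | ethyl (Z)-3-(4,4,5,5-tetramethyl-1,3,2-dioxaborolan-2-yl)prop-2-enoate | CCOC(=O)/C=C\B1OC(C)(C)C(C)(C)O1
F4 | step 2 | all-endo Diels–Alder adduct (C10 epimer of 6) | C[C@]12OC(=O)[C@](O)(C=C1C)[C@H](C(=O)OCC)[C@@H]2B3OC(C)(C)C(C)(C)O3
F5 | step 2 | C10-epimeric boryl tetronate (C10 epimer of 8) | C[C@]12OC3=CC(=O)O[C@@]3(C=C1C)[C@H](C(=O)OCC)[C@@H]2B4OC(C)(C)C(C)(C)O4
F6 | step 3 | C15 bromoacetate of 6 | C[C@]12OC(=O)[C@](OC(=O)CBr)(C=C1C)[C@@H](C(=O)OCC)[C@@H]2B3OC(C)(C)C(C)(C)O3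
F7 | step 3 | C15 (triphenylphosphonio)acetate bromide of 6 | C[C@]12OC(=O)[C@](OC(=O)C[P+](c3ccccc3)(c4ccccc4)c5ccccc5)(C=C1C)[C@@H](C(=O)OCC)[C@@H]2B6OC(C)(C)C(C)(C)O6.[Br-]
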